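The vessel is stirred at constant volume, and north-east, south and north-west differ in how the charge goes in.

| flask | first end groups | second end groups | protic impurity | remark | time |
|---|---|---|---|---|---|
| zeta | 0.050 M | 0.051 M | 5 mM | run made earlier |  |
| delta | 0.050 M | 0.051 M | 2.5 mM | run made earlier |  |
| gamma | 0.050 M | 0.051 M | 10 mM | run made earlier |  |
| theta | 0.10 M | 0.051 M | 5 mM | run made earlier |  |
| north-east | 0.050 M | 0.0510 M | 5.00 mM | everything together at the start | 5.0 h |
| south | 0.050 M (fed, over 4.0 h) | 0.0510 M | 5.00 mM | all else is in the flask from the start; the feed brings no volume worth counting | 5.0 h |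
| north-west | 0.050 M | 0.0510 M (fed, over 4.0 h) | 5.00 mM | all else is in the flask from the start; the feed brings no volume worth counting | 5.0 h |

| run | time / h | links / % | side product A / % | first end groups / % |
|---|---|---|---|---|
| zeta | 0.250 | 39.2 | 18.4 | 20.6 |
| zeta | 0.833 | 36.4 | 28.1 | 4.7 |
| zeta | 1.33 | 32.9 | 30.1 | 3.0 |
| zeta | 2.00 | 29.7 | 33.0 | 2.4 |
| zeta | 3.00 | 27.4 | 33.5 | 1.6 |
| delta | 0.500 | 40.1 | 27.1 | 8.2 |
| delta | 1.50 | 32.4 | 32.6 | 2.5 |
| delta | 3.00 | 28.4 | 35.8 | 1.4 |
| delta | 4.00 | 26.3 | 36.4 | 0.8 |
| delta | 6.00 | 24.8 | 36.9 | 0.3 |
| gamma | 1.33 | 31.4 | 27.0 | 2.9 |
| gamma | 2.50 | 27.2 | 29.4 | 1.9 |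
| gamma | 4.00 | 24.0 | 29.9 | 0.6 |
| gamma | 5.00 | 23.1 | 30.7 | 0.6 |
| gamma | 6.00 | 22.2 | 31.2 | 0.8 |
| theta | 1.33 | 20.4 | 35.3 | 2.0 |
| theta | 2.50 | 17.6 | 35.7 | 1.2 |
| theta | 4.00 | 16.4 | 36.2 | 0.2 |
| theta | 5.00 | 16.2 | 36.6 | 0.4 |
| theta | 6.00 | 15.8 | 36.4 | 0 |

(each reading ± 0.3 percentage points)

- the numbers in the tables scatter with a standard deviation of 0.3 percentage points

* the flask that comes out highest in share of links in links plus side product A, or "all alike" when all lie within 1.5 percentage points (north-east / south / north-west / all alike)
* share of links in links plus side product A at the end, north-east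
* share of links in links plus side product A at the end, south
* share of links in links plus side product A at the end, north-west

I take the fast step as complete and reckon with what it leaves free. I assume that protic impurity quenches first end groups one for one, which makes it the limiting reagent of that step. The fraction of the charge lost this way is the quench share, protic impurity charged over first end groups charged: 10.0% for these charges.

A second way comes from the readings. I tally links plus 2 times side product A plus first end groups. The delta run gives 99.9% at 4.00 h and the gamma run 84.4% at 4.00 h, a drop of 16 points. Their quench shares differ by 15 points, so the two ways agree on that difference.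

They part on theta. Its quench share equals delta's 5.00%, yet its tally at 5.00 h reads 89.8%. The tally is the one that cheats: delta's figure stands above the 95.0% of charge its quench leaves free, so the doubled side product A is a stand-in, not a count. I keep the quotient.

The quench share does not separate the three flasks, since their charges are equal. The readings must do that. North-east has the charges of zeta, but the zeta readings stop at 3.00 h. The share of links reads 42.9% at 5.00 h in gamma, with twice the impurity of zeta, and 40.2% at 6.00 h in delta, with half of it, and I put north-east between these two readings. The same share reads 30.7% at 5.00 h in theta, where first end groups stand at 1.96 times the second. North-west, with second end groups arriving slowly, leans towards theta, and south leans the other way.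

The forecast names south, with north-east 42%, south 50% and north-west 34%, on the ground that “first end groups stay scarce amid free second end groups”.

The simulation gives north-east 41.5%, south 48.5% and north-west 36.2%, so south comes out highest.

    first end groups + second end groups ⇌ links + by-product (K = 2.00, k = 0.0330 M⁻¹ s⁻¹)
    first end groups + links → side product B (k = 0.0120 M⁻¹ s⁻¹)
    first end groups + protic impurity → quenched substrate (k = 0.930 M⁻¹ s⁻¹)
    first end groups + by-product → side product A (k = 0.0460 M⁻¹ s⁻¹)

North-east ends with quenched substrate at 10.0%, the quench share of 10.0%. The neighbouring flask is north-west with 0.013 M of first end groups and the impurity unchanged. Its quench share is 38.5%, which leaves 61.5% free. It ends with quenched substrate at 38.5%, while first end groups, links, side product A and side product B, which counts as two, together hold 61.5%. Links there stand at 34.0% against side product A at 15.9%, a share of 68.1%.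

The readings stem from a simulated flask on assumed constants.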